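A steady ratio between two readings tempts one to call a flask at rest. The missing share, meaning the charge less side product and target, read 0.233 of the target in the dawn run at 120 s and 0.243 in the dusk run at 2.00 min, yet side product in the dusk run went on from 64.2% to 92.9% by 6.00 min. I had to decide whether to leave the dawn flask for 25 min or take its target early.

all flasks: gas phase 0.013 mM (held)
- dawn: starting material 2.0 × 10⁻⁴ M; the very flask that is asked about, followed so far
- dusk: starting material 1.0 × 10⁻⁴ M; run made earlier
- flask: starting material 2.0 × 10⁻⁴ M; time 25 min

- dawn (time / s: side product / %, target / %): 10.0: 22.3, 38.1; 20.0: 31.9, 49.0; 50.0: 45.4, 44.6; 120: 65.6, 27.9
- dusk (time / min: side product / %, target / %): 2.00: 64.2, 28.8; 6.00: 92.9, 5.8; 12.0: 99.6, 0.5; 20.0: 99.7, 0.3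

(standard deviation of a reading: 0.3 percentage points)

- at the start none of the gas phase is in solution
- the reaction counts as stopped when no species that holds the starting material changes by six tenths of a point or more over the second half of the time

1. which holds at 25 min: what has brought the reaction to rest, or that it has not come to rest (all of the starting material has reacted / forward and back rates have come level / it is still moving)
2. amount of side product at 25 min, in percent of the starting material charged

I froze that ratio, so that target and missing share fell together. From the dusk readings I read λ = 0.401 min⁻¹, the late first-order fall of target with the gas held, my drain constant, a pseudo-first-order constant. The dawn run, at twice the charge, read 0.402 min⁻¹ over its last interval. Starting from its last reading, I reckoned 0.00275% target at 25 min. By the same reckoning, target and missing share together stood at 0.51 percentage points at half that time, inside the margin for rest. So I would take target early, near the 49.0% read at 20.0 s, for the dawn run read 27.9% by 120 s.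

The forecast gave all of the starting material has reacted and 99.9% side product, holding that “doubling the charge barely matters”.

The flask gave all of the starting material has reacted and >99.9% side product.

    gas phase ⇌ dissolved gas, rate k1*(csat - [dissolved gas]) (kL = 1.90 s⁻¹)
    starting material + dissolved gas ⇌ target (K = 2.60 × 10⁵ L mol⁻¹, k = 8700 L mol⁻¹ s⁻¹)
    starting material → side product (k = 0.0350 s⁻¹)

At 1.06 min in the asked flask, starting material went to side product at 0.30 of its forward rate into target, with a half-life by that step of 0.33 min, shorter than the 25 min allowed. Up to 25 min, backward turnover of the target step reached >99.9% of the forward one, leaving 0% net. Carried from 120 s, λ gives 0.414% target at 12.5 min, where this flask held 0.414%. For the same flask left until 6.0 min, λ gives 5.61%, and that flask held 5.63%.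

The readings stem from a simulated flask on assumed constants; the scatter is artificial.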